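**Retrosynthetic overview**

- The strategy rests on the C3–C4 bond of the seven-carbon chain, numbered from the styryl end: C1=C2 alkene on ring A, C3 enol carbon, C4 central CH, C5 ketone, C6–C7 ethylene on ring B. This is the bond between the feruloyl carbonyl carbon and the central carbon of the unsymmetrical 1,3-diketone.
- Disconnection 1 (last C–C bond made) is C3–C4: C-acylation of the magnesium chelate of a tert-butyl β-keto ester (C4–C7, ring B) with silyl-protected feruloyl chloride (C1–C3, ring A). The ester carboxyl on C4 is a traceless activator, later lost as isobutene and CO2.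
- Disconnection 2 is C4–C5: acylation of Meldrum's acid with silyl-protected dihydroferulic acid, then tert-butanolysis.
- No ring is formed at any stage. Rings A and B arrive intact in ferulic and dihydroferulic acid, the E alkene comes from ferulic acid, and both phenols travel as TBS ethers that are removed last.

Key step: step 6

Assumption: the target is the chelated enol tautomer of a β-diketone; keto and enol forms interconvert freely, so the route delivers the diketone, and the drawn Z-enol, conjugated with the styryl group, is taken as the form that should prevail at equilibrium.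

**Route**

Step 1
Reactants: 1 ferulic acid
Product: 3 (E)-3-[4-(tert-butyldimethylsilyloxy)-3-methoxyphenyl]prop-2-enoic acid, via bis-silylated ferulate 2 (not isolated)
Conditions: TBSCl (2.4 equiv), imidazole (5 equiv), DMF, rt; then AcOH/THF/H2O (3:1:1), rt
Reagents that add atoms: tert-butyldimethylsilyl chloride (TBSCl), CC(C)(C)[Si](C)(C)Cl
Why: Imidazole-promoted silylation caps both the phenol and the acid, and the much more labile silyl ester of 2 should then be hydrolysed selectively by aqueous acetic acid while the aryl silyl ether stays (protection followed by selective silyl ester hydrolysis).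

Step 2
Reactants: 3 (E)-3-[4-(tert-butyldimethylsilyloxy)-3-methoxyphenyl]prop-2-enoic acid
Product: 4 (E)-3-[4-(tert-butyldimethylsilyloxy)-3-methoxyphenyl]prop-2-enoyl chloride
Conditions: (COCl)2 (1.5 equiv), DMF (cat.), CH2Cl2, 0 °C to rt; volatiles removed, used crude
Reagents that add atoms: oxalyl chloride, O=C(Cl)C(=O)Cl
Why: Vilsmeier-type activation with oxalyl chloride and catalytic DMF converts the acid into its chloride under mild conditions that should leave the aryl silyl ether and the E alkene untouched.

Step 3
Reactants: 5 3-(4-hydroxy-3-methoxyphenyl)propanoic acid (dihydroferulic acid)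
Product: 7 3-[4-(tert-butyldimethylsilyloxy)-3-methoxyphenyl]propanoic acid, via bis-silylated dihydroferulate 6 (not isolated)
Conditions: TBSCl (2.4 equiv), imidazole (5 equiv), DMF, rt; then AcOH/THF/H2O (3:1:1), rt
Reagents that add atoms: tert-butyldimethylsilyl chloride (TBSCl), CC(C)(C)[Si](C)(C)Cl
Why: The same silylation and selective silyl ester hydrolysis as in step 1, here on the saturated acid, should leave only the phenol protected.

Step 4
Reactants: 7 3-[4-(tert-butyldimethylsilyloxy)-3-methoxyphenyl]propanoic acid; 8 Meldrum's acid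
Product: 9 5-{3-[4-(tert-butyldimethylsilyloxy)-3-methoxyphenyl]-1-hydroxypropylidene}-2,2-dimethyl-1,3-dioxane-4,6-dione
Conditions: DCC (1.1 equiv), DMAP (1.5 equiv), CH2Cl2, 0 °C to rt; filtration, cold aq. KHSO4 wash
Reagents that add atoms: none
Why: Carbodiimide activation with DMAP as acyl-transfer catalyst and base (Steglich-type coupling) lets the acidic ring carbon of Meldrum's acid be C-acylated, giving the enolised acyl Meldrum's acid and forming the C4–C5 bond.

Step 5
Reactants: 9 acyl Meldrum's acid
Product: 11 tert-butyl 5-[4-(tert-butyldimethylsilyloxy)-3-methoxyphenyl]-3-oxopentanoate, via acylketene 10 (not isolated)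
Conditions: t-BuOH (5 equiv), toluene, 90 °C
Reagents that add atoms: tert-butanol, CC(C)(C)O
Why: On heating, the acyl Meldrum's acid should undergo cycloreversion with loss of acetone and CO2 to acylketene 10, which tert-butanol traps as the β-keto ester (Meldrum's acid route to β-keto esters).

Step 6
Reactants: 11 tert-butyl 5-[4-(tert-butyldimethylsilyloxy)-3-methoxyphenyl]-3-oxopentanoate; 4 (E)-3-[4-(tert-butyldimethylsilyloxy)-3-methoxyphenyl]prop-2-enoyl chloride
Product: 14 tert-butyl (E)-5-[4-(tert-butyldimethylsilyloxy)-3-methoxyphenyl]-2-{3-[4-(tert-butyldimethylsilyloxy)-3-methoxyphenyl]propanoyl}-3-oxopent-4-enoate, via chloromagnesium enolate 12 (not isolated), via chloromagnesium triketone chelate 13 (not isolated)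
Conditions: MgCl2 (1.1 equiv), pyridine (2.2 equiv), CH2Cl2, 0 °C; then 4 (1.1 equiv), 0 °C to rt; cold 1 M HCl work-up
Reagents that add atoms: none
Why: MgCl2 and pyridine enolise the doubly activated C4 methylene of 11 under soft conditions to the six-membered chloromagnesium chelate 12, whose central carbon adds to the carbonyl of acid chloride 4 and expels chloride (addition–elimination), forming the C3–C4 bond. The closest known reaction type is the MgCl2/tertiary-amine C-acylation of β-keto esters and malonates with acid chlorides, a Claisen-type condensation that mirrors the feruloyl transfer onto a diketide in curcuminoid biosynthesis. No ring is closed and no lasting stereocentre is created: the central carbon of 14 is enolisable and configurationally labile, and the E alkene is carried unchanged from ferulic acid. The step needs C- over O-acylation, which the tight O,O-chelation of magnesium should secure by tying up both oxygens and leaving carbon as the nucleophilic site, and 1,2- over 1,4-attack on the cinnamoyl unit, which follows from the far higher electrophilicity of the acyl chloride carbon compared with a β-carbon deactivated by the para-silyloxy donor. The more acidic product is captured at once as chelate 13 by the second equivalent of pyridine, which should stop a second acylation and hold the tricarbonyl array until the cold acidic work-up releases 14. Regiochemistry of enolisation is not in question, because only the methylene flanked by the two carbonyls is acidic enough under these conditions.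

Step 7
Reactants: 14 bis-silyl triketo tert-butyl ester
Product: 16 (4Z,6E)-1,7-bis[4-(tert-butyldimethylsilyloxy)-3-methoxyphenyl]-5-hydroxyhepta-4,6-dien-3-one, via diacylacetic acid 15 (not isolated)
Conditions: TFA/CH2Cl2 (1:4), 0 °C to rt; evaporation from toluene
Reagents that add atoms: none
Why: Acidolysis of the tert-butyl ester (loss of the tert-butyl cation as isobutene) frees diacylacetic acid 15, which as a β-keto acid should decarboxylate spontaneously through a cyclic transition state to the β-diketone, obtained as its chelated enol, while aryl silyl ethers tolerate anhydrous TFA.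

Step 8
Reactants: 16 bis-silyl dihydrocurcumin
Product: 17 (4Z,6E)-5-hydroxy-1,7-bis(4-hydroxy-3-methoxyphenyl)hepta-4,6-dien-3-one (dihydrocurcumin, CID5372374)
Conditions: TBAF (2.5 equiv), AcOH (3 equiv), THF, 0 °C
Reagents that add atoms: none
Why: Fluoride-mediated desilylation cleaves both aryl Si–O bonds, the acetic acid buffer prevents the build-up of phenolate and enolate that degrades curcuminoids, and tautomer equilibration should settle on the hydrogen-bonded Z-enol conjugated with the styryl group.

**Compound list**

1 | ferulic acid, (E)-3-(4-hydroxy-3-methoxyphenyl)prop-2-enoic acid | COc1cc(/C=C/C(=O)O)ccc1O | starting material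
2 | tert-butyldimethylsilyl (E)-3-[4-(tert-butyldimethylsilyloxy)-3-methoxyphenyl]prop-2-enoate | COc1cc(/C=C/C(=O)O[Si](C)(C)C(C)(C)C)ccc1O[Si](C)(C)C(C)(C)C | intermediate
3 | (E)-3-[4-(tert-butyldimethylsilyloxy)-3-methoxyphenyl]prop-2-enoic acid | COc1cc(/C=C/C(=O)O)ccc1O[Si](C)(C)C(C)(C)C | intermediate
4 | (E)-3-[4-(tert-butyldimethylsilyloxy)-3-methoxyphenyl]prop-2-enoyl chloride | COc1cc(/C=C/C(Cl)=O)ccc1O[Si](C)(C)C(C)(C)C | intermediate
5 | dihydroferulic acid, 3-(4-hydroxy-3-methoxyphenyl)propanoic acid | COc1cc(CCC(=O)O)ccc1O | starting material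
6 | tert-butyldimethylsilyl 3-[4-(tert-butyldimethylsilyloxy)-3-methoxyphenyl]propanoate | COc1cc(CCC(=O)O[Si](C)(C)C(C)(C)C)ccc1O[Si](C)(C)C(C)(C)C | intermediate
7 | 3-[4-(tert-butyldimethylsilyloxy)-3-methoxyphenyl]propanoic acid | COc1cc(CCC(=O)O)ccc1O[Si](C)(C)C(C)(C)C | intermediate
8 | Meldrum's acid, 2,2-dimethyl-1,3-dioxane-4,6-dione | CC1(C)OC(=O)CC(=O)O1 | starting material
9 | 5-{3-[4-(tert-butyldimethylsilyloxy)-3-methoxyphenyl]-1-hydroxypropylidene}-2,2-dimethyl-1,3-dioxane-4,6-dione (acyl Meldrum's acid, enol form) | COc1cc(CCC(O)=C2C(=O)OC(C)(C)OC2=O)ccc1O[Si](C)(C)C(C)(C)C | intermediate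
10 | 5-[4-(tert-butyldimethylsilyloxy)-3-methoxyphenyl]pent-1-ene-1,3-dione (acylketene) | COc1cc(CCC(=O)C=C=O)ccc1O[Si](C)(C)C(C)(C)C | intermediate
11 | tert-butyl 5-[4-(tert-butyldimethylsilyloxy)-3-methoxyphenyl]-3-oxopentanoate | COc1cc(CCC(=O)CC(=O)OC(C)(C)C)ccc1O[Si](C)(C)C(C)(C)C | intermediate
12 | chloromagnesium enolate (O,O-chelate) of β-keto ester 11, drawn as its ions | COc1cc(CCC(=O)[CH-]C(=O)OC(C)(C)C)ccc1O[Si](C)(C)C(C)(C)C.[Mg+2].[Cl-] | intermediate
13 | chloromagnesium chelate of triketo ester 14, drawn as its ions | COc1cc(/C=C/C(=O)[C-](C(=O)OC(C)(C)C)C(=O)CCc2ccc(O[Si](C)(C)C(C)(C)C)c(OC)c2)ccc1O[Si](C)(C)C(C)(C)C.[Mg+2].[Cl-] | intermediate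
14 | tert-butyl (E)-5-[4-(tert-butyldimethylsilyloxy)-3-methoxyphenyl]-2-{3-[4-(tert-butyldimethylsilyloxy)-3-methoxyphenyl]propanoyl}-3-oxopent-4-enoate (triketo tautomer drawn; central carbon configurationally labile) | COc1cc(/C=C/C(=O)C(C(=O)OC(C)(C)C)C(=O)CCc2ccc(O[Si](C)(C)C(C)(C)C)c(OC)c2)ccc1O[Si](C)(C)C(C)(C)C | intermediate
15 | (E)-5-[4-(tert-butyldimethylsilyloxy)-3-methoxyphenyl]-2-{3-[4-(tert-butyldimethylsilyloxy)-3-methoxyphenyl]propanoyl}-3-oxopent-4-enoic acid | COc1cc(/C=C/C(=O)C(C(=O)O)C(=O)CCc2ccc(O[Si](C)(C)C(C)(C)C)c(OC)c2)ccc1O[Si](C)(C)C(C)(C)C | intermediate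
16 | (4Z,6E)-1,7-bis[4-(tert-butyldimethylsilyloxy)-3-methoxyphenyl]-5-hydroxyhepta-4,6-dien-3-one | COc1cc(/C=C/C(O)=C/C(=O)CCc2ccc(O[Si](C)(C)C(C)(C)C)c(OC)c2)ccc1O[Si](C)(C)C(C)(C)C | intermediate
17 | (4Z,6E)-5-hydroxy-1,7-bis(4-hydroxy-3-methoxyphenyl)hepta-4,6-dien-3-one (dihydrocurcumin, CID5372374) | COc1cc(/C=C/C(O)=C/C(=O)CCc2ccc(O)c(OC)c2)ccc1O | target

**Step count and risk**

Total step count: 8. Longest linear sequence: 6 steps (steps 3, 4, 5, 6, 7 and 8, from dihydroferulic acid 5).

Steps most likely to fail:

1. Step 6. Acyl transfer to the crowded, doubly stabilised enolate may be slow. The electron-rich cinnamoyl chloride could then be lost to O-acylation, conjugate addition or hydrolysis, or the triacylmethane could shed an acyl group by retro-Claisen cleavage during work-up. The fallback sets out from 7 and comes back to the route at 17, making the C1=C2 alkene (styryl-end numbering) instead of the C3–C4 bond. Acid 7 is converted with 1,1'-carbonyldiimidazole (THF, rt) into 1-{3-[4-(tert-butyldimethylsilyloxy)-3-methoxyphenyl]propanoyl}imidazole F1. F1 is added without isolation to an excess of the lithium enolate of acetone (acetone, LiN(iPr)2, THF, −78 °C) to give 6-[4-(tert-butyldimethylsilyloxy)-3-methoxyphenyl]hexane-2,4-dione F2. F2 is then condensed with vanillin in a boron-templated aldol condensation (Pabon reaction: B2O3, B(OBu)3, catalytic n-BuNH2, EtOAc, 70 °C; then warm dilute HCl). Boron chelation blocks the central carbon, and the terminal methyl group should react in preference to the more hindered methylene on the other flank. This should give the E alkene and the mono-silyl ether (4Z,6E)-1-[4-(tert-butyldimethylsilyloxy)-3-methoxyphenyl]-5-hydroxy-7-(4-hydroxy-3-methoxyphenyl)hepta-4,6-dien-3-one F3. Any silyl loss during the acidic hydrolysis only anticipates the last operation. Desilylation of F3 under the conditions of step 8 rejoins the route at 17.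

2. Step 7. The tert-butyl cation may alkylate the electron-rich rings in a Friedel–Crafts sense, and the strong acid may cause premature silyl ether loss or acyl cleavage of the triacylmethane before decarboxylation. The fallback sets out from 9 and comes back to the route at 16, replacing acidolysis by a neutral palladium-catalysed deallylation. Heating 9 with allyl alcohol (toluene, 90 °C, through acylketene 10) should give prop-2-enyl 5-[4-(tert-butyldimethylsilyloxy)-3-methoxyphenyl]-3-oxopentanoate F4. C-Acylation with 4 under the conditions of step 6 proceeds through the chloromagnesium enolate F5 and the chloromagnesium chelate F6 of the product. It should give prop-2-enyl (E)-5-[4-(tert-butyldimethylsilyloxy)-3-methoxyphenyl]-2-{3-[4-(tert-butyldimethylsilyloxy)-3-methoxyphenyl]propanoyl}-3-oxopent-4-enoate F7. Treatment of F7 with Pd(OAc)2 and PPh3 in the presence of HCO2H and Et3N (THF, rt) is a Tsuji–Trost deallylation. The zerovalent palladium formed in situ ionises the allyl ester, formate reduces the allyl fragment to propene, and the liberated acid 15 decarboxylates to 16.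

3. Step 5. The hindered alcohol may trap acylketene 10 too slowly, so that ketene dimerisation or collapse to the methyl ketone by adventitious water and decarboxylation competes. The fallback sets out from 7 and comes back to the route at 11, bypassing Meldrum's acid by a decarboxylative Claisen condensation. Acid 7 is converted with (COCl)2 and catalytic DMF (CH2Cl2, 0 °C to rt) into 3-[4-(tert-butyldimethylsilyloxy)-3-methoxyphenyl]propanoyl chloride F8. F8 acylates the magnesium enolate of mono-tert-butyl malonate (mono-tert-butyl malonate, MgCl2, Et3N, MeCN, 0 °C to rt). The resulting 2-(tert-butoxycarbonyl)-5-[4-(tert-butyldimethylsilyloxy)-3-methoxyphenyl]-3-oxopentanoic acid F9 is not isolated and should lose CO2 on mild acidic work-up to give 11.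

**Further compounds**

F1 | step 6 | 1-{3-[4-(tert-butyldimethylsilyloxy)-3-methoxyphenyl]propanoyl}imidazole | COc1cc(CCC(=O)n2ccnc2)ccc1O[Si](C)(C)C(C)(C)C
F2 | step 6 | 6-[4-(tert-butyldimethylsilyloxy)-3-methoxyphenyl]hexane-2,4-dione | COc1cc(CCC(=O)CC(C)=O)ccc1O[Si](C)(C)C(C)(C)C
F3 | step 6 | (4Z,6E)-1-[4-(tert-butyldimethylsilyloxy)-3-methoxyphenyl]-5-hydroxy-7-(4-hydroxy-3-methoxyphenyl)hepta-4,6-dien-3-one | COc1cc(/C=C/C(O)=C/C(=O)CCc2ccc(O[Si](C)(C)C(C)(C)C)c(OC)c2)ccc1O
F4 | step 7 | prop-2-enyl 5-[4-(tert-butyldimethylsilyloxy)-3-methoxyphenyl]-3-oxopentanoate | COc1cc(CCC(=O)CC(=O)OCC=C)ccc1O[Si](C)(C)C(C)(C)C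
F5 | step 7 | chloromagnesium enolate of allyl β-keto ester F4, drawn as its ions | COc1cc(CCC(=O)[CH-]C(=O)OCC=C)ccc1O[Si](C)(C)C(C)(C)C.[Mg+2].[Cl-]
F6 | step 7 | chloromagnesium chelate of allyl triketo ester F7, drawn as its ions | COc1cc(/C=C/C(=O)[C-](C(=O)OCC=C)C(=O)CCc2ccc(O[Si](C)(C)C(C)(C)C)c(OC)c2)ccc1O[Si](C)(C)C(C)(C)C.[Mg+2].[Cl-]
F7 | step 7 | prop-2-enyl (E)-5-[4-(tert-butyldimethylsilyloxy)-3-methoxyphenyl]-2-{3-[4-(tert-butyldimethylsilyloxy)-3-methoxyphenyl]propanoyl}-3-oxopent-4-enoate | COc1cc(/C=C/C(=O)C(C(=O)OCC=C)C(=O)CCc2ccc(O[Si](C)(C)C(C)(C)C)c(OC)c2)ccc1O[Si](C)(C)C(C)(C)C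
F8 | step 5 | 3-[4-(tert-butyldimethylsilyloxy)-3-methoxyphenyl]propanoyl chloride | COc1cc(CCC(Cl)=O)ccc1O[Si](C)(C)C(C)(C)C
F9 | step 5 | 2-(tert-butoxycarbonyl)-5-[4-(tert-butyldimethylsilyloxy)-3-methoxyphenyl]-3-oxopentanoic acid | COc1cc(CCC(=O)C(C(=O)O)C(=O)OC(C)(C)C)ccc1O[Si](C)(C)C(C)(C)C
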